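## The problem

Target 15, 2-[2-[4-hydroxy-3-[4-[2-(3-hydroxyphenyl)ethyl]phenoxy]phenyl]ethyl]benzene-1,4-diol, is an open-chain bis(bibenzyl). Ring A (3-hydroxyphenyl) and ring B (1,4-disubstituted) are joined by one CH2CH2 bridge, ring C (4-hydroxy-3-aryloxyphenyl) and ring D (2,5-dihydroxyphenyl) by a second, and a diaryl ether oxygen runs from C4 of ring B to C3 of ring C. There is no stereocentre and no fused ring, so nothing has to be controlled in space; the task is three ring-to-ring links and the order in which four phenolic hydroxyls are exposed. The ether carbon of ring C lies ortho to an oxygen substituent, so that C–O bond must be made at a hindered, electron-rich position. Ring D is an alkylhydroquinone: air oxidises it, quickly in base, and its quinone form is destroyed by base and adds nucleophiles such as chloride, so it should appear late and never meet base. The phenols of rings A and C would compete in the etherification and would not survive a one-electron oxidant, so they need masks that come off without base. The key step rests on ring D being the reduced form of a 2-alkyl-1,4-benzoquinone. The parent quinone 12 has four equivalent C–H carbons, so the bond from the ring D carbon to its bridge CH2 can be made by adding one primary alkyl radical, with no regiochemical question, and that radical is available from a 3-arylpropanoic acid by loss of CO2.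

## Retrosynthesis

**15 back to 13.** No skeletal bond is cut. The two aryl acetates of 14 are removed by acid methanolysis, and 14 is the dithionite reduction product of quinone 13. Reduction must come before acid treatment because HCl adds to quinones, and base is excluded at both stages. This leaves a quinone whose rings A and C carry electron-poor, acid-labile masks.

**13 back to 11 and 12.** The bond between the ring D carbon and the adjacent bridge CH2 is cut, giving diacetate acid 11 and 1,4-benzoquinone 12. The neighbouring cut through the CH2–CH2 bond (olefination of a ring C aldehyde with a 2,5-dimethoxybenzyl ylide) would carry ring D as a dimethyl ether and end with a fourfold demethylation next to a free hydroquinone. The cut at the ring C side would need an sp2–sp3 coupling. The radical cut takes ring D from the cheapest possible source, in its stable oxidised form, and makes the rest a simple arylpropanoic acid. The forward reaction must generate a primary radical from the carboxylate without oxidising the arenes, and must stop at monoalkylation.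

**11 back to 8.** Only protecting groups change. Acetates are wanted in the key step because they lower the electron density of rings A and C and leave under acid. They would not survive the basic steps that build the skeleton, so the skeleton is assembled as dimethyl ether methyl ester 8. Hot HBr in acetic acid cleaves both ethers and the ester at once to diphenol acid 9, and acetylation of 9 gives 11.

**8 back to 5 and 7.** The ether C–O bond on the ring C side is cut, giving phenol 5 and aryl bromide 7 for an Ullmann coupling. The opposite polarity would need a ring B halide with no activation and a ring C catechol whose two oxygens had to be told apart. In the chosen polarity 5 has one hydroxyl, and the bromine of 7 enters exactly where the ether oxygen must sit. The coupling has to tolerate an ortho methoxy group and a methyl ester.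

**5 back to 1 and 2.** The central C–C bond of the A–B bridge is cut as a C=C bond: Horner–Wadsworth–Emmons olefination of aldehyde 2 with phosphonate 1 gives stilbene 3. One hydrogenation then saturates the alkene and removes the benzyl group, so the ring B hydroxyl appears free while the ring A oxygen stays methylated. Both partners are simple benzene derivatives.

**7 back to 6.** The C–Br bond is cut. In ester 6 the methoxy group directs bromination to its ortho position, since the para position carries the side chain and the two ortho positions are equivalent.

## Roads not taken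

**Alternative 1:** Ring A would be built rather than bought. Two C–C bonds of ring A are cut, giving keto acetal A2 (which already holds rings B, C and D, with ring D as its dimethyl ether) and the bis(silyl) dienol ether A3 of methyl acetoacetate. With TiCl4 the terminal carbon of A3 attacks the acetal carbon and C2 condenses with the ketone, a formal [3+3] cyclocondensation that closes ring A as the 6-alkylsalicylate A1.
- Merits: the 1,3-relation of hydroxyl and alkyl group is fixed by the reagent pair, the chemistry is purely polar, and no oxidant touches the electron-rich rings. In that last respect it is safer than the radical step of the chosen plan.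
- Weak points: ring A is the simplest ring of the target and is available as a meta-methoxybenzyl reagent. A2 can only be made after every other bond of the molecule is in place, so the sequence is long and linear. The ester carbon of A1 has to be removed again by saponification and thermal decarboxylation of a salicylic acid. Ring D ends as a dimethyl ether that needs a Lewis acid demethylation at the hydroquinone stage.
- Comparison: the chosen plan is convergent, needs no carbon that is later excised, and frees ring D by a mild reduction.

**Alternative 2:** Ring C would start as a cyclohexanone. The ether O–C bond is cut at the ketone oxidation level: the phenoxide of 5 displaces bromide from bromoketone A5 by SN2 reaction to give aryloxy ketone A4, and dehydrogenation then turns the ketone ring into the phenol ring C.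
- Merits: substitution at an sp3 carbon next to a carbonyl replaces a copper coupling at a hindered aryl bromide, and here this road is better than the chosen one. The 4-substituted cyclohexanone is symmetrical, so bromination has no regiochemical issue, and the ring C hydroxyl emerges free and correctly placed. It shares phenol 5 with the chosen route.
- Weak points: A5 needs its own synthesis with the ring D arm attached. Phenoxide can cause elimination or Favorskii-type reaction of an alpha-bromoketone. The aromatisation requires two dehydrogenations in a molecule with two bibenzyl bridges that can themselves be dehydrogenated. Ring D again arrives as a dimethyl ether.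
- Comparison: the chosen plan buys ring C at the right oxidation level and forms the ether in one known step; it sets this economy against the easier C–O bond formation of A4.

**Alternative 3:** Ring B would be made by cycloaddition. Two C–C bonds of ring B are cut, giving methyl coumalate A8 and aryl ynol ether A7. A [4+2] cycloaddition across C3 and C6 of the pyrone, followed by loss of CO2, gives the 4-aryloxybenzoate A6.
- Merits: the ether oxygen is attached to an sp carbon before ring B exists, so no aryl C–O coupling is needed. The para pattern follows from the polarisation of both partners, and CO2 is the only by-product. On these counts it is cleaner than the Ullmann step.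
- Weak points: ring B is a plain para-disubstituted benzene. Aryl ynol ethers take several steps to make and are sensitive to acid and heat. The ester of A6 must still be converted into the CH2CH2 bridge to ring A by reduction, olefination and hydrogenation. Ring D is again a dimethyl ether.
- Comparison: the chosen plan makes the same A–B bridge in two steps from purchased benzenes and accepts a copper coupling in return.

Key step: step 7

## Route

Remark: compounds 1, 2, 6 and 12 are taken as purchased. The target has no stereocentre; the only descriptor in the route is the E geometry of 3, which step 2 erases.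

Step 1
Reactants: 1 diethyl (3-methoxybenzyl)phosphonate; 2 4-(benzyloxy)benzaldehyde
Product: 3 (E)-1-(benzyloxy)-4-[2-(3-methoxyphenyl)ethenyl]benzene
Conditions: KOtBu, THF, 0 °C to rt
Reagents that add atoms: none
Why: Horner–Wadsworth–Emmons olefination of a non-enolisable aromatic aldehyde with a benzylic phosphonate anion; reversible addition and elimination should give the E stilbene, whose geometry is removed in step 2 anyway.

Step 2
Reactants: 3 (E)-1-(benzyloxy)-4-[2-(3-methoxyphenyl)ethenyl]benzene
Product: 5 4-[2-(3-methoxyphenyl)ethyl]phenol, via 1-(benzyloxy)-4-[2-(3-methoxyphenyl)ethyl]benzene 4 (not isolated)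
Conditions: H2 (1 atm), 10% Pd/C, EtOAc/MeOH, rt
Reagents that add atoms: none
Why: Heterogeneous catalytic hydrogenation saturates the stilbene C=C and then hydrogenolyses the benzyl ether, so one operation should deliver the ring A–B phenol; the aryl methyl ether is inert.

Step 3
Reactants: 6 methyl 3-(4-methoxyphenyl)propanoate
Product: 7 methyl 3-(3-bromo-4-methoxyphenyl)propanoate
Conditions: NBS, MeCN, rt
Reagents that add atoms: N-bromosuccinimide, O=C1CCC(=O)N1Br
Why: Electrophilic aromatic bromination; the methoxy group directs, its para position is blocked by the side chain and its two ortho positions are equivalent, so a single monobromide is expected.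

Step 4
Reactants: 5 4-[2-(3-methoxyphenyl)ethyl]phenol; 7 methyl 3-(3-bromo-4-methoxyphenyl)propanoate
Product: 8 methyl 3-[4-methoxy-3-[4-[2-(3-methoxyphenyl)ethyl]phenoxy]phenyl]propanoate
Conditions: CuI (10 mol %), N,N-dimethylglycine hydrochloride (30 mol %), Cs2CO3, 1,4-dioxane, 100 °C, Ar
Reagents that add atoms: none
Why: Ullmann diaryl ether synthesis with a monovalent copper and amino acid catalyst, a system known to couple phenols with electron-rich and ortho-substituted aryl bromides; 5 has a single hydroxyl, and the methyl ester and ethers should be stable to anhydrous Cs2CO3.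

Step 5
Reactants: 8 methyl 3-[4-methoxy-3-[4-[2-(3-methoxyphenyl)ethyl]phenoxy]phenyl]propanoate
Product: 9 3-[4-hydroxy-3-[4-[2-(3-hydroxyphenyl)ethyl]phenoxy]phenyl]propanoic acid
Conditions: 48% aq HBr, AcOH, reflux
Reagents that add atoms: water, O
Why: Acidic cleavage of aryl methyl ethers (protonation, then SN2 attack of bromide on the methyl group) runs together with acid hydrolysis of the methyl ester; the diaryl ether offers bromide no sp3 carbon and, like the bibenzyl bridges, should survive.

Step 6
Reactants: 9 3-[4-hydroxy-3-[4-[2-(3-hydroxyphenyl)ethyl]phenoxy]phenyl]propanoic acid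
Product: 11 3-[4-acetoxy-3-[4-[2-(3-acetoxyphenyl)ethyl]phenoxy]phenyl]propanoic acid, via mixed acetic carboxylic anhydride 10 (not isolated)
Conditions: Ac2O, pyridine, DMAP (cat.), CH2Cl2, 0 °C to rt; then H2O, THF, rt
Reagents that add atoms: acetic anhydride, CC(=O)OC(C)=O; water, O
Why: Nucleophile-catalysed O-acetylation of both phenols; the carboxyl group is acylated to the mixed anhydride 10, which water should cleave quickly while the aryl acetates remain.

Step 7
Reactants: 11 3-[4-acetoxy-3-[4-[2-(3-acetoxyphenyl)ethyl]phenoxy]phenyl]propanoic acid; 12 1,4-benzoquinone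
Product: 13 2-[2-[4-acetoxy-3-[4-[2-(3-acetoxyphenyl)ethyl]phenoxy]phenyl]ethyl]-1,4-benzoquinone
Conditions: AgNO3 (0.3 equiv), (NH4)2S2O8 (1.5 equiv, added slowly), 12 (3 equiv), MeCN/H2O 1:1, 65 °C
Reagents that add atoms: none
Why: This is the silver-catalysed persulfate decarboxylative alkylation of a quinone, a Minisci-type radical substitution that is known for primary alkanoic acids and 1,4-benzoquinone. Persulfate oxidises monovalent silver to divalent silver, which oxidises the carboxylate of 11; loss of CO2 leaves a primary 2-arylethyl radical. This nucleophilic radical adds to an electron-poor C=C bond of 12, and oxidation of the adduct radical with loss of a proton restores the quinone and completes the bond between the bridge CH2 and the ring D carbon. No ring closes and no stereocentre is formed. Regiochemistry does not arise because the four C–H carbons of 12 are equivalent. Monoalkylation is needed and should be secured by the excess of 12 and by the lower electrophilicity and greater hindrance of alkylquinone 13. Selectivity for the carboxylate over the arenes is also needed; the acetates lower the electron density of rings A and C, and no free phenol is present.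

Step 8
Reactants: 13 2-[2-[4-acetoxy-3-[4-[2-(3-acetoxyphenyl)ethyl]phenoxy]phenyl]ethyl]-1,4-benzoquinone
Product: 14 2-[2-[4-acetoxy-3-[4-[2-(3-acetoxyphenyl)ethyl]phenoxy]phenyl]ethyl]benzene-1,4-diol
Conditions: Na2S2O4, EtOAc/H2O, rt, Ar
Reagents that add atoms: none
Why: Dithionite reduces a quinone to its hydroquinone rapidly in a neutral two-phase system in which aryl acetates are not hydrolysed; the reduction precedes acid treatment because HCl adds to quinones.

Step 9
Reactants: 14 2-[2-[4-acetoxy-3-[4-[2-(3-acetoxyphenyl)ethyl]phenoxy]phenyl]ethyl]benzene-1,4-diol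
Product: 15 2-[2-[4-hydroxy-3-[4-[2-(3-hydroxyphenyl)ethyl]phenoxy]phenyl]ethyl]benzene-1,4-diol
Conditions: HCl (1.25 M in MeOH, degassed), Ar, 40 °C
Reagents that add atoms: none
Why: Acid-catalysed transesterification passes both acetyl groups to methanol as methyl acetate; the absence of base and oxygen should keep the hydroquinone ring D reduced.

## Compound list

1 | diethyl (3-methoxybenzyl)phosphonate | CCOP(=O)(Cc1cccc(OC)c1)OCC | starting material
2 | 4-(benzyloxy)benzaldehyde | O=Cc1ccc(OCc2ccccc2)cc1 | starting material
3 | (E)-1-(benzyloxy)-4-[2-(3-methoxyphenyl)ethenyl]benzene | COc1cccc(/C=C/c2ccc(OCc3ccccc3)cc2)c1 | intermediate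
4 | 1-(benzyloxy)-4-[2-(3-methoxyphenyl)ethyl]benzene | COc1cccc(CCc2ccc(OCc3ccccc3)cc2)c1 | intermediate (not isolated)
5 | 4-[2-(3-methoxyphenyl)ethyl]phenol | COc1cccc(CCc2ccc(O)cc2)c1 | intermediate
6 | methyl 3-(4-methoxyphenyl)propanoate | COC(=O)CCc1ccc(OC)cc1 | starting material
7 | methyl 3-(3-bromo-4-methoxyphenyl)propanoate | COC(=O)CCc1ccc(OC)c(Br)c1 | intermediate
8 | methyl 3-[4-methoxy-3-[4-[2-(3-methoxyphenyl)ethyl]phenoxy]phenyl]propanoate | COC(=O)CCc1ccc(OC)c(Oc2ccc(CCc3cccc(OC)c3)cc2)c1 | intermediate
9 | 3-[4-hydroxy-3-[4-[2-(3-hydroxyphenyl)ethyl]phenoxy]phenyl]propanoic acid | OC(=O)CCc1ccc(O)c(Oc2ccc(CCc3cccc(O)c3)cc2)c1 | intermediate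
10 | acetic 3-[4-acetoxy-3-[4-[2-(3-acetoxyphenyl)ethyl]phenoxy]phenyl]propanoic anhydride | CC(=O)OC(=O)CCc1ccc(OC(C)=O)c(Oc2ccc(CCc3cccc(OC(C)=O)c3)cc2)c1 | intermediate (not isolated)
11 | 3-[4-acetoxy-3-[4-[2-(3-acetoxyphenyl)ethyl]phenoxy]phenyl]propanoic acid | CC(=O)Oc1cccc(CCc2ccc(Oc3cc(CCC(=O)O)ccc3OC(C)=O)cc2)c1 | intermediate
12 | 1,4-benzoquinone | O=C1C=CC(=O)C=C1 | starting material
13 | 2-[2-[4-acetoxy-3-[4-[2-(3-acetoxyphenyl)ethyl]phenoxy]phenyl]ethyl]-1,4-benzoquinone | CC(=O)Oc1cccc(CCc2ccc(Oc3cc(CCC4=CC(=O)C=CC4=O)ccc3OC(C)=O)cc2)c1 | intermediate
14 | 2-[2-[4-acetoxy-3-[4-[2-(3-acetoxyphenyl)ethyl]phenoxy]phenyl]ethyl]benzene-1,4-diol | CC(=O)Oc1cccc(CCc2ccc(Oc3cc(CCc4cc(O)ccc4O)ccc3OC(C)=O)cc2)c1 | intermediate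
15 | 2-[2-[4-hydroxy-3-[4-[2-(3-hydroxyphenyl)ethyl]phenoxy]phenyl]ethyl]benzene-1,4-diol | Oc1cccc(CCc2ccc(Oc3cc(CCc4cc(O)ccc4O)ccc3O)cc2)c1 | target

## Step count and risks

Total: 9 steps. Longest linear sequence: 8 steps (1, 2, 4, 5, 6, 7, 8, 9); step 3 is a one-step branch.

**Step 7 (key step).**
- What may go wrong: divalent silver or sulfate radical anion may attack the arenes or the benzylic CH2 groups instead of the carboxylate. The acetates may hydrolyse in the hot acidic aqueous medium, and the freed phenols would then be oxidised. A second alkylation of 13 is also possible.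
- Fallback: a non-oxidative radical chain, from 11 back to 14. Coupling of 11 with N-hydroxypyridine-2-thione (DCC, CH2Cl2, dark) gives the Barton ester 2-thioxopyridin-1(2H)-yl 3-[4-acetoxy-3-[4-[2-(3-acetoxyphenyl)ethyl]phenoxy]phenyl]propanoate F1. Visible-light irradiation of F1 with excess 12 in CH2Cl2 at 0 °C releases the same primary radical without an external oxidant. The radical adds to 12, the adduct takes up the pyridylthio group, and excess 12 re-oxidises it to 2-[2-[4-acetoxy-3-[4-[2-(3-acetoxyphenyl)ethyl]phenoxy]phenyl]ethyl]-3-(pyridin-2-ylsulfanyl)-1,4-benzoquinone F2. Raney Ni in THF removes the sulfur substituent and reduces the quinone, rejoining the route at 14.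

**Step 4.**
- What may go wrong: copper may insert slowly into the electron-rich, ortho-substituted C–Br bond, so that hydrodebromination of 7 and cleavage of the methyl ester by carbonate and traces of water take over.
- Fallback: the ether is formed by nucleophilic aromatic substitution and the A–B bridge is built afterwards, from 1 back to 8. Fischer esterification of purchased 3-(3-hydroxy-4-methoxyphenyl)propanoic acid gives methyl 3-(3-hydroxy-4-methoxyphenyl)propanoate F3. Its phenoxide displaces fluoride from 4-fluorobenzaldehyde (K2CO3, DMF, 120 °C) to give methyl 3-[3-(4-formylphenoxy)-4-methoxyphenyl]propanoate F4. Horner–Wadsworth–Emmons reaction of F4 with 1 (KOtBu, THF, 0 °C) gives methyl 3-[4-methoxy-3-[4-[(E)-2-(3-methoxyphenyl)ethenyl]phenoxy]phenyl]propanoate F5, and hydrogenation over Pd/C rejoins the route at 8.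

**Step 5.**
- What may go wrong: the ortho-flanked ring C methyl ether may cleave incompletely before long heating in strong acid starts to degrade the material. Partial O-acetylation by the solvent would not matter, because step 6 acetylates anyway.
- Fallback: ester and ethers are cleaved separately, the ethers with a Lewis acid, from 8 back to 9. Saponification with LiOH in THF/H2O gives 3-[4-methoxy-3-[4-[2-(3-methoxyphenyl)ethyl]phenoxy]phenyl]propanoic acid F6. BBr3 in CH2Cl2 from −78 °C to rt, followed by aqueous work-up, cleaves both methyl ethers and rejoins the route at 9.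

**Step 9.**
- What may go wrong: traces of oxygen may re-oxidise ring D during methanolysis and work-up, giving quinone and quinhydrone, with addition of HCl to the quinone as a consequence.
- Fallback: the free hydroquinone diacetate is avoided, from 13 back to 15. Reductive acetylation of 13 (Zn dust, Ac2O, pyridine) gives the air-stable tetraacetate 2-[2-[4-acetoxy-3-[4-[2-(3-acetoxyphenyl)ethyl]phenoxy]phenyl]ethyl]-1,4-phenylene diacetate F7, which can be purified without precautions. A single degassed HCl/MeOH treatment then removes all four acetates and arrives at 15, so only the final product is handled under exclusion of air.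

## Further compounds

F1 | step 7 | 2-thioxopyridin-1(2H)-yl 3-[4-acetoxy-3-[4-[2-(3-acetoxyphenyl)ethyl]phenoxy]phenyl]propanoate | CC(=O)Oc1cccc(CCc2ccc(Oc3cc(CCC(=O)On4ccccc4=S)ccc3OC(C)=O)cc2)c1
F2 | step 7 | 2-[2-[4-acetoxy-3-[4-[2-(3-acetoxyphenyl)ethyl]phenoxy]phenyl]ethyl]-3-(pyridin-2-ylsulfanyl)-1,4-benzoquinone | CC(=O)Oc1cccc(CCc2ccc(Oc3cc(CCC4=C(Sc5ccccn5)C(=O)C=CC4=O)ccc3OC(C)=O)cc2)c1
F3 | step 4 | methyl 3-(3-hydroxy-4-methoxyphenyl)propanoate | COC(=O)CCc1ccc(OC)c(O)c1
F4 | step 4 | methyl 3-[3-(4-formylphenoxy)-4-methoxyphenyl]propanoate | COC(=O)CCc1ccc(OC)c(Oc2ccc(C=O)cc2)c1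
F5 | step 4 | methyl 3-[4-methoxy-3-[4-[(E)-2-(3-methoxyphenyl)ethenyl]phenoxy]phenyl]propanoate | COC(=O)CCc1ccc(OC)c(Oc2ccc(/C=C/c3cccc(OC)c3)cc2)c1
F6 | step 5 | 3-[4-methoxy-3-[4-[2-(3-methoxyphenyl)ethyl]phenoxy]phenyl]propanoic acid | OC(=O)CCc1ccc(OC)c(Oc2ccc(CCc3cccc(OC)c3)cc2)c1
F7 | step 9 | 2-[2-[4-acetoxy-3-[4-[2-(3-acetoxyphenyl)ethyl]phenoxy]phenyl]ethyl]-1,4-phenylene diacetate | CC(=O)Oc1cccc(CCc2ccc(Oc3cc(CCc4cc(OC(C)=O)ccc4OC(C)=O)ccc3OC(C)=O)cc2)c1
A1 | alternative 1 | methyl 2-[2-[4-[5-[2-(2,5-dimethoxyphenyl)ethyl]-2-methoxyphenoxy]phenyl]ethyl]-6-hydroxybenzoate | COC(=O)c1c(O)cccc1CCc1ccc(Oc2cc(CCc3cc(OC)ccc3OC)ccc2OC)cc1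
A2 | alternative 1 | 5-[4-[5-[2-(2,5-dimethoxyphenyl)ethyl]-2-methoxyphenoxy]phenyl]-1,1-dimethoxypentan-3-one | COC(OC)CC(=O)CCc1ccc(Oc2cc(CCc3cc(OC)ccc3OC)ccc2OC)cc1
A3 | alternative 1 | 1-methoxy-1,3-bis(trimethylsilyloxy)buta-1,3-diene (double-bond isomers as formed) | COC(O[Si](C)(C)C)=CC(=C)O[Si](C)(C)C
A4 | alternative 2 | 4-[2-(2,5-dimethoxyphenyl)ethyl]-2-[4-[2-(3-methoxyphenyl)ethyl]phenoxy]cyclohexan-1-one (racemic mixture of diastereomers) | COc1cccc(CCc2ccc(OC3CC(CCc4cc(OC)ccc4OC)CCC3=O)cc2)c1
A5 | alternative 2 | 2-bromo-4-[2-(2,5-dimethoxyphenyl)ethyl]cyclohexan-1-one (racemic mixture of diastereomers) | COc1ccc(OC)c(CCC2CCC(=O)C(Br)C2)c1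
A6 | alternative 3 | methyl 4-[5-[2-(2,5-dimethoxyphenyl)ethyl]-2-methoxyphenoxy]benzoate | COC(=O)c1ccc(Oc2cc(CCc3cc(OC)ccc3OC)ccc2OC)cc1
A7 | alternative 3 | 4-[2-(2,5-dimethoxyphenyl)ethyl]-2-(ethynyloxy)-1-methoxybenzene | C#COc1cc(CCc2cc(OC)ccc2OC)ccc1OC
A8 | alternative 3 | methyl coumalate (methyl 2-oxo-2H-pyran-5-carboxylate) | COC(=O)C1=COC(=O)C=C1
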